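One count holds through this flask: a step that takes one radical gives one back, so the carriers of a chain keep their number until the transfer agent or a pairing takes them out.

substrate 1.7 M; coupling partner 2.55 M; transfer agent 0.170 M; initiator 34 mM; time 3.0 min

    target → over-reaction product (k1 = 0.0054 s⁻¹)
    initiator → 2 initiating radical (k2 = 0.0040 s⁻¹)
    coupling partner + by-product ⇌ idle adduct, settled at all times (K3 = 2.4 M⁻¹)
    2 first chain carrier → ended chains B (k4 = 2 × 10⁸ M⁻¹ s⁻¹)
    substrate + initiating radical → capped initiator + first chain carrier (k5 = 8.7 × 10⁵ M⁻¹ s⁻¹)
    coupling partner + first chain carrier → target + second chain carrier (k6 = 7.1 × 10⁵ M⁻¹ s⁻¹)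
    2 idle radical → ended radicals (k7 = 2 × 10⁷ M⁻¹ s⁻¹)
    transfer agent + first chain carrier → side product + idle radical (k8 = 1.2 × 10⁶ M⁻¹ s⁻¹)
    2 second chain carrier → ended chains A (k9 = 1 × 10⁹ M⁻¹ s⁻¹)
    crystals ⇌ by-product, rate k10*(cs10 - [by-product]) while solid is left; crystals form when [by-product] > cs10 (cs10 = 0.88 M, k10 = 0.45 s⁻¹)
    substrate + second chain carrier → by-product + first chain carrier (k11 = 22000 M⁻¹ s⁻¹)

* part of the substrate that has reacted at 3.0 min
* share of the unused coupling partner that is free and not bound as idle adduct, at 3.0 min

- a species is counted by the substrate in it: one ended chains B counts as two
- amounts and yields of by-product count idle adduct and crystals too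
- where a step has two of a species, its rate is k times that concentration squared, and two are used at each turn
- given per volume of solution although it is solid: crystals
- run time (flask): 3.0 min

We ask first for the end state, in fractions of the charge. The initiator, wholly broken, gives fragments amounting to 4.00% of the substrate charged. A fragment uses one substrate on entry and another each time the second chain carrier returns, and at the charges the first chain carrier divides between coupling partner and transfer agent at 8.87 to one. So we carry 9.87, the substrate turned per fragment, our kinetic chain length, and with that ratio held our reckoned end state stands at 39.5% reacted. It is approached as the initiator breaks, with a half-life of 2.9 min, so 51.3% of it has broken by 3.0 min.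

With the ratio kept and no pairing, this gives 20.3%. We take that as a ceiling, because by our reckoning the coupling partner loses about 22.6% of its charge by 3.0 min, binding counted, against 20.5% for the transfer agent, so the ratio falls. For a floor we take that whole loss off the coupling partner, hold the transfer agent at its charge, and remove the 3.06% of fragments that pairing of the second chain carrier ends, which gives 15.7%.

The forecast says 18.5% reacted and 90% free, holding that “the coupling-to-transfer rate ratio gives a chain length of about 8”. Its 8 is not our 9.87, yet its figure lies inside our bracket.

The flask gives 19.6% reacted and 89.0% free; with the other charges and the time held, the reacted part has moved 5 points at 25.1 mM or 43.1 mM of initiator. The neighbour flask with 0.020 M of initiator reckons to 11.9% by the same product and reads 11.7%. This flask has not come to rest at 3.0 min, with 49% of its initiator still there. By 30.0 min this flask has 0.0747% of its initiator left and the reacted part at 38.2%, against our reckoned end state of 39.5%. Over that time the target in this flask falls from 10.6% to 0.0678% of the substrate charged.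

Its constants come from no measurement; what happens was integrated by code.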